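The pyran ring is opened at O1–C2 and ring B is removed from C2, which leaves an open chain in which C2, C3, C4 and the E-styryl alkene on C4 form a γ,δ-unsaturated acid with the C3 benzyl group and the C4–C4a (ring A) bond anti. The Ireland–Claisen rearrangement of an (R,E)-1,3-diarylallyl 3-arylpropanoate builds this array in one operation: it forms C3–C4, shifts the alkene into the E-styryl position and relays the carbinol configuration to C3 and C4, closing no ring. Its precursor is the acyclic ester of a ring A cinnamyl-type carbinol. Ring B is then added to an aldehyde and the pyran closes last through the C2 benzylic cation.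

Key step: step 7

Assumption: in the oxazaborolidine reduction of step 4 the ring-bound 4-silyloxyphenyl group is taken to act as the larger ketone substituent, as aryl does in aryl alkyl ketones, so that the (S)-catalyst gives the (R)-carbinol; the sense would be checked on the first batch by MTPA ester analysis and the (R)-catalyst used instead if it is reversed.

Step 1
Reactants: 1 2-hydroxy-4-methoxybenzaldehyde
Product: 2 4-methoxy-2-(methoxymethoxy)benzaldehyde
Conditions: MOMCl (1.5 equiv), iPr2NEt (2 equiv), CH2Cl2, 0 °C to rt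
Reagents that add atoms: chloromethyl methyl ether (MOMCl), COCCl
Why: Williamson-type O-alkylation of the phenol by the reactive α-chloro ether gives the MOM acetal, which masks the future O1 through all basic, hydride and organolithium steps and is removed by the acid of step 11.

Step 2
Reactants: 2 4-methoxy-2-(methoxymethoxy)benzaldehyde; 3 4'-hydroxyacetophenone
Product: 4 (E)-1-(4-hydroxyphenyl)-3-[4-methoxy-2-(methoxymethoxy)phenyl]prop-2-en-1-one
Conditions: KOH (50% aq., 5 equiv), EtOH, rt; AcOH to pH 6, 0 °C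
Reagents that add atoms: none
Why: Claisen–Schmidt condensation, in which the non-enolisable aldehyde accepts the acetophenone enolate (excess KOH carries the ketone as its phenoxide) and E1cB dehydration gives the conjugated enone with the thermodynamic E geometry.

Step 3
Reactants: 4 (E)-1-(4-hydroxyphenyl)-3-[4-methoxy-2-(methoxymethoxy)phenyl]prop-2-en-1-one
Product: 5 (E)-3-[4-methoxy-2-(methoxymethoxy)phenyl]-1-[4-(triisopropylsilyloxy)phenyl]prop-2-en-1-one
Conditions: iPr3SiCl (1.3 equiv), imidazole (2.5 equiv), DMF, rt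
Reagents that add atoms: triisopropylsilyl chloride (iPr3SiCl), CC(C)[Si](Cl)(C(C)C)C(C)C
Why: Imidazole-promoted O-silylation of the phenol gives a bulky aryl silyl ether that should survive amide bases, hydrides, aryllithium and mild acid and that is a weaker donor than an alkoxy group.

Step 4
Reactants: 5 (E)-3-[4-methoxy-2-(methoxymethoxy)phenyl]-1-[4-(triisopropylsilyloxy)phenyl]prop-2-en-1-one
Product: 6 (R,E)-3-[4-methoxy-2-(methoxymethoxy)phenyl]-1-[4-(triisopropylsilyloxy)phenyl]prop-2-en-1-ol
Conditions: (S)-1-methyl-3,3-diphenyltetrahydro-1H,3H-pyrrolo[1,2-c][1,3,2]oxazaborole (0.2 equiv), catecholborane (1.5 equiv), toluene, −78 °C; MeOH, then aq. NaOH/NaHCO3 wash; Et3N-deactivated silica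
Reagents that add atoms: none
Why: Corey–Bakshi–Shibata reduction, in which the ketone binds the catalyst boron anti to its aryl group and hydride passes from the coordinated catecholborane to one carbonyl face, so that the (R)-carbinol is set by catalyst control while the cold borane leaves the alkene alone.

Step 5
Reactants: 7 3-(4-hydroxyphenyl)propanoic acid
Product: 9 3-[4-(triisopropylsilyloxy)phenyl]propanoic acid, via bis-silyl ester 8 (not isolated)
Conditions: iPr3SiCl (2.3 equiv), imidazole (5 equiv), DMF, rt; then K2CO3 (1.2 equiv), MeOH–THF–H2O, 0 °C; 1 M HCl to pH 4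
Reagents that add atoms: triisopropylsilyl chloride (iPr3SiCl), CC(C)[Si](Cl)(C(C)C)C(C)C
Why: Silylation of both acidic OH groups followed by mild carbonate solvolysis, which should cleave only the labile silyl ester and leave the hindered aryl silyl ether.

Step 6
Reactants: 6 (R,E)-3-[4-methoxy-2-(methoxymethoxy)phenyl]-1-[4-(triisopropylsilyloxy)phenyl]prop-2-en-1-ol; 9 3-[4-(triisopropylsilyloxy)phenyl]propanoic acid
Product: 10 (R,E)-3-[4-methoxy-2-(methoxymethoxy)phenyl]-1-[4-(triisopropylsilyloxy)phenyl]allyl 3-[4-(triisopropylsilyloxy)phenyl]propanoate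
Conditions: DCC (1.2 equiv), 4-(dimethylamino)pyridine (0.1 equiv), CH2Cl2, 0 °C; filtered through basic alumina, used at once
Reagents that add atoms: none
Why: Steglich esterification acylates the carbinol oxygen without breaking its C–O bond, so the R configuration is retained under non-acidic conditions, and the ionisation-prone ester is not stored.

Step 7
Reactants: 10 (R,E)-3-[4-methoxy-2-(methoxymethoxy)phenyl]-1-[4-(triisopropylsilyloxy)phenyl]allyl 3-[4-(triisopropylsilyloxy)phenyl]propanoate
Product: 13 (2R,3R,E)-3-[4-methoxy-2-(methoxymethoxy)phenyl]-2-[4-(triisopropylsilyloxy)benzyl]-5-[4-(triisopropylsilyloxy)phenyl]pent-4-enoic acid, via silyl ketene acetal 11 (not isolated), via trimethylsilyl ester 12 (not isolated)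
Conditions: 10 added to LiN(iPr)2 (1.3 equiv) and Me3SiCl–Et3N (premixed, 2 equiv), THF, −78 °C, then to rt; MeOH–H2O, NaH2PO4 buffer (pH 5)
Reagents that add atoms: none
Why: Kinetic deprotonation of the ester α-CH2 by LiN(iPr)2 in THF without HMPA, with Me3SiCl present to trap the enolate, should give the (E)-silyl ketene acetal 11 with the CH2Ar group cis to the allylic oxygen; on warming, 11 undergoes a concerted suprafacial [3,3]-sigmatropic shift through a chair transition state that forms the bond between the α-carbon and the alkene carbon bearing ring A (future C3–C4), breaks the allylic C–O bond and moves the alkene, and the silyl ester 12 is hydrolysed on work-up. The closest known reaction type is the Ireland–Claisen rearrangement of esters of enantioenriched secondary (E)-allylic alcohols with 1,3-chirality transfer. No ring is closed in this step, so no mode of ring closure arises. The relative (anti) configuration of the two new stereocentres is controlled by the pairing of the E ketene acetal with the E alkene in the chair, and their absolute (2R,3R) configuration by the (R)-carbinol, whose aryl group lies equatorial and so fixes the alkene face that is attacked and also the E geometry of the new styryl alkene. The step needs one enolate geometry and one chair, which are secured by HMPA-free kinetic enolisation with in situ silylation and by the acyclic E-allyl ester with its equatorial carbinol aryl. The carbinol aryl and the conjugation gained in the new styrene should let the shift run at or below room temperature, which limits ionisation and 1,3-acyloxy migration of the doubly activated ester.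

Step 8
Reactants: 13 (2R,3R,E)-3-[4-methoxy-2-(methoxymethoxy)phenyl]-2-[4-(triisopropylsilyloxy)benzyl]-5-[4-(triisopropylsilyloxy)phenyl]pent-4-enoic acid
Product: 14 (2R,3R,E)-3-[4-methoxy-2-(methoxymethoxy)phenyl]-2-[4-(triisopropylsilyloxy)benzyl]-5-[4-(triisopropylsilyloxy)phenyl]pent-4-en-1-ol
Conditions: LiAlH4 (2 equiv), THF, 0 °C to rt; Na2SO4·10H2O quench
Reagents that add atoms: none
Why: Hydride reduction of the carboxylate by LiAlH4 gives the primary alcohol without touching the stereocentres, the unactivated styryl alkene, the MOM acetal or the aryl silyl ethers at 0 °C.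

Step 9
Reactants: 14 (2R,3R,E)-3-[4-methoxy-2-(methoxymethoxy)phenyl]-2-[4-(triisopropylsilyloxy)benzyl]-5-[4-(triisopropylsilyloxy)phenyl]pent-4-en-1-ol
Product: 15 (2R,3R,E)-3-[4-methoxy-2-(methoxymethoxy)phenyl]-2-[4-(triisopropylsilyloxy)benzyl]-5-[4-(triisopropylsilyloxy)phenyl]pent-4-enal
Conditions: Dess–Martin periodinane (1.3 equiv), pyridine (3 equiv), CH2Cl2, 0 °C to rt; used crude
Reagents that add atoms: none
Why: Dess–Martin oxidation stops at the aldehyde under buffered, nearly neutral conditions, so the epimerisable α-stereocentre should be preserved.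

Step 10
Reactants: 15 (2R,3R,E)-3-[4-methoxy-2-(methoxymethoxy)phenyl]-2-[4-(triisopropylsilyloxy)benzyl]-5-[4-(triisopropylsilyloxy)phenyl]pent-4-enal; 16 1-bromo-2,4-dimethoxybenzene
Product: 18 (1RS,2R,3R,E)-1-(2,4-dimethoxyphenyl)-3-[4-methoxy-2-(methoxymethoxy)phenyl]-2-[4-(triisopropylsilyloxy)benzyl]-5-[4-(triisopropylsilyloxy)phenyl]pent-4-en-1-ol, via 2,4-dimethoxyphenyllithium 17 (not isolated)
Conditions: 16 (1.4 equiv), n-BuLi (1.35 equiv), THF, −78 °C; then 15, −78 °C; H2O–NaHCO3 quench
Reagents that add atoms: none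
Why: Bromine–lithium exchange gives the aryllithium, whose 1,2-addition to the aldehyde at −78 °C outruns enolisation; the new carbinol centre forms as an epimer mixture (Felkin–Anh bias only), which is harmless because this centre is ionised in step 11.

Step 11
Reactants: 18 (1RS,2R,3R,E)-1-(2,4-dimethoxyphenyl)-3-[4-methoxy-2-(methoxymethoxy)phenyl]-2-[4-(triisopropylsilyloxy)benzyl]-5-[4-(triisopropylsilyloxy)phenyl]pent-4-en-1-ol
Product: 21 (2R,3R,4R)-2-(2,4-dimethoxyphenyl)-7-methoxy-3-[4-(triisopropylsilyloxy)benzyl]-4-[(E)-4-(triisopropylsilyloxy)styryl]chroman, via phenolic carbinol 19 (not isolated), via benzylic cation 20 (not isolated)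
Conditions: TsOH·H2O (0.2 equiv), MeOH–CH2Cl2 (1:1), 0 °C to 35 °C
Reagents that add atoms: none
Why: Acid-catalysed acetal exchange with methanol removes the MOM group as dimethoxymethane, the 2,4-dimethoxybenzylic carbinol ionises (SN1) and the ring A phenol oxygen captures cation 20 in a 6-exo cycloetherification that forms O1–C2; C2 is set by substrate control, because closure through a chair-like array with the C3 benzyl and C4 styryl groups equatorial places the 2-aryl group equatorial too, and since the closure is reversible through 20 the all-equatorial 2,3-trans-3,4-trans chroman should prevail from both carbinol epimers.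

Step 12
Reactants: 21 (2R,3R,4R)-2-(2,4-dimethoxyphenyl)-7-methoxy-3-[4-(triisopropylsilyloxy)benzyl]-4-[(E)-4-(triisopropylsilyloxy)styryl]chroman
Product: 22 caraganin C
Conditions: Bu4NF (2.5 equiv), AcOH (2.5 equiv), THF, 0 °C
Reagents that add atoms: none
Why: Fluoride-induced desilylation frees both phenols, acetic acid buffers the phenoxides, and the methyl ethers and the chroman should be untouched.

Compound list
1 | 2-hydroxy-4-methoxybenzaldehyde | COc1ccc(C=O)c(O)c1 | starting material
2 | 4-methoxy-2-(methoxymethoxy)benzaldehyde | COCOc1cc(OC)ccc1C=O | intermediate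
3 | 4'-hydroxyacetophenone | CC(=O)c1ccc(O)cc1 | starting material
4 | (E)-1-(4-hydroxyphenyl)-3-[4-methoxy-2-(methoxymethoxy)phenyl]prop-2-en-1-one | COCOc1cc(OC)ccc1/C=C/C(=O)c1ccc(O)cc1 | intermediate
5 | (E)-3-[4-methoxy-2-(methoxymethoxy)phenyl]-1-[4-(triisopropylsilyloxy)phenyl]prop-2-en-1-one | COCOc1cc(OC)ccc1/C=C/C(=O)c1ccc(O[Si](C(C)C)(C(C)C)C(C)C)cc1 | intermediate
6 | (R,E)-3-[4-methoxy-2-(methoxymethoxy)phenyl]-1-[4-(triisopropylsilyloxy)phenyl]prop-2-en-1-ol | O[C@H](/C=C/c1ccc(OC)cc1OCOC)c1ccc(O[Si](C(C)C)(C(C)C)C(C)C)cc1 | intermediate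
7 | 3-(4-hydroxyphenyl)propanoic acid | OC(=O)CCc1ccc(O)cc1 | starting material
8 | triisopropylsilyl 3-[4-(triisopropylsilyloxy)phenyl]propanoate | CC(C)[Si](OC(=O)CCc1ccc(O[Si](C(C)C)(C(C)C)C(C)C)cc1)(C(C)C)C(C)C | intermediate (not isolated)
9 | 3-[4-(triisopropylsilyloxy)phenyl]propanoic acid | OC(=O)CCc1ccc(O[Si](C(C)C)(C(C)C)C(C)C)cc1 | intermediate
10 | (R,E)-3-[4-methoxy-2-(methoxymethoxy)phenyl]-1-[4-(triisopropylsilyloxy)phenyl]allyl 3-[4-(triisopropylsilyloxy)phenyl]propanoate | O=C(CCc1ccc(O[Si](C(C)C)(C(C)C)C(C)C)cc1)O[C@H](/C=C/c1ccc(OC)cc1OCOC)c1ccc(O[Si](C(C)C)(C(C)C)C(C)C)cc1 | intermediate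
11 | (E)-trimethylsilyl ketene acetal of 10 (CH2Ar cis to the allylic oxygen, R carbinol) | C[Si](C)(C)O/C(=C/Cc1ccc(O[Si](C(C)C)(C(C)C)C(C)C)cc1)O[C@H](/C=C/c1ccc(OC)cc1OCOC)c1ccc(O[Si](C(C)C)(C(C)C)C(C)C)cc1 | intermediate (not isolated)
12 | trimethylsilyl (2R,3R,E)-3-[4-methoxy-2-(methoxymethoxy)phenyl]-2-[4-(triisopropylsilyloxy)benzyl]-5-[4-(triisopropylsilyloxy)phenyl]pent-4-enoate | C[Si](C)(C)OC(=O)[C@H](Cc1ccc(O[Si](C(C)C)(C(C)C)C(C)C)cc1)[C@H](c1ccc(OC)cc1OCOC)/C=C/c1ccc(O[Si](C(C)C)(C(C)C)C(C)C)cc1 | intermediate (not isolated)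
13 | (2R,3R,E)-3-[4-methoxy-2-(methoxymethoxy)phenyl]-2-[4-(triisopropylsilyloxy)benzyl]-5-[4-(triisopropylsilyloxy)phenyl]pent-4-enoic acid | OC(=O)[C@H](Cc1ccc(O[Si](C(C)C)(C(C)C)C(C)C)cc1)[C@H](c1ccc(OC)cc1OCOC)/C=C/c1ccc(O[Si](C(C)C)(C(C)C)C(C)C)cc1 | intermediate
14 | (2R,3R,E)-3-[4-methoxy-2-(methoxymethoxy)phenyl]-2-[4-(triisopropylsilyloxy)benzyl]-5-[4-(triisopropylsilyloxy)phenyl]pent-4-en-1-ol | OC[C@H](Cc1ccc(O[Si](C(C)C)(C(C)C)C(C)C)cc1)[C@H](c1ccc(OC)cc1OCOC)/C=C/c1ccc(O[Si](C(C)C)(C(C)C)C(C)C)cc1 | intermediate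
15 | (2R,3R,E)-3-[4-methoxy-2-(methoxymethoxy)phenyl]-2-[4-(triisopropylsilyloxy)benzyl]-5-[4-(triisopropylsilyloxy)phenyl]pent-4-enal | O=C[C@H](Cc1ccc(O[Si](C(C)C)(C(C)C)C(C)C)cc1)[C@H](c1ccc(OC)cc1OCOC)/C=C/c1ccc(O[Si](C(C)C)(C(C)C)C(C)C)cc1 | intermediate
16 | 1-bromo-2,4-dimethoxybenzene | COc1ccc(Br)c(OC)c1 | starting material
17 | 2,4-dimethoxyphenyllithium | [Li]c1ccc(OC)cc1OC | intermediate (not isolated)
18 | (1RS,2R,3R,E)-1-(2,4-dimethoxyphenyl)-3-[4-methoxy-2-(methoxymethoxy)phenyl]-2-[4-(triisopropylsilyloxy)benzyl]-5-[4-(triisopropylsilyloxy)phenyl]pent-4-en-1-ol (both C1 epimers) | OC(c1ccc(OC)cc1OC)[C@H](Cc1ccc(O[Si](C(C)C)(C(C)C)C(C)C)cc1)[C@H](c1ccc(OC)cc1OCOC)/C=C/c1ccc(O[Si](C(C)C)(C(C)C)C(C)C)cc1 | intermediate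
19 | (1RS,2R,3R,E)-1-(2,4-dimethoxyphenyl)-3-(2-hydroxy-4-methoxyphenyl)-2-[4-(triisopropylsilyloxy)benzyl]-5-[4-(triisopropylsilyloxy)phenyl]pent-4-en-1-ol | OC(c1ccc(OC)cc1OC)[C@H](Cc1ccc(O[Si](C(C)C)(C(C)C)C(C)C)cc1)[C@H](c1ccc(OC)cc1O)/C=C/c1ccc(O[Si](C(C)C)(C(C)C)C(C)C)cc1 | intermediate (not isolated)
20 | 2,4-dimethoxybenzylic cation derived from 19 by loss of the carbinol OH | [CH+](c1ccc(OC)cc1OC)[C@H](Cc1ccc(O[Si](C(C)C)(C(C)C)C(C)C)cc1)[C@H](c1ccc(OC)cc1O)/C=C/c1ccc(O[Si](C(C)C)(C(C)C)C(C)C)cc1 | intermediate (not isolated)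
21 | (2R,3R,4R)-2-(2,4-dimethoxyphenyl)-7-methoxy-3-[4-(triisopropylsilyloxy)benzyl]-4-[(E)-4-(triisopropylsilyloxy)styryl]chroman | COc1ccc2c(c1)O[C@@H](c1ccc(OC)cc1OC)[C@H](Cc1ccc(O[Si](C(C)C)(C(C)C)C(C)C)cc1)[C@H]2/C=C/c1ccc(O[Si](C(C)C)(C(C)C)C(C)C)cc1 | intermediate
22 | caraganin C, (2R,3R,4R)-2-(2,4-dimethoxyphenyl)-3-(4-hydroxybenzyl)-4-[(E)-4-hydroxystyryl]-7-methoxychroman | COc1ccc2c(c1)O[C@@H](c1ccc(OC)cc1OC)[C@H](Cc1ccc(O)cc1)[C@H]2/C=C/c1ccc(O)cc1 | target

Total step count: 12. Longest linear sequence: 11 steps (steps 1 to 4 and 6 to 12, from compound 1); step 5 is the side branch.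

Steps most likely to fail

Step 7. The doubly activated allylic ester may ionise or undergo 1,3-acyloxy migration before enolisation. The base may also deprotonate the diarylallylic carbinol C–H, or reaction may leak through the minor enolate geometry or a boat transition state. Each process lowers the chirality transfer or the anti ratio. The fallback forms C3–C4 by auxiliary-controlled conjugate addition and C3–CH2Ar by auxiliary-controlled alkylation, so no allylic C–O bond is involved. It sets out from aldehyde 2 and returns to the route at alcohol 14.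
- Acceptor: Knoevenagel–Doebner condensation of 2 with malonic acid (pyridine, piperidine, 90 °C) gives (E)-3-[4-methoxy-2-(methoxymethoxy)phenyl]acrylic acid F1. Pivaloyl chloride, Et3N, LiCl and (R)-4-phenyl-2-oxazolidinone (THF, −20 °C to rt) convert it into the N-enoyl oxazolidinone F2.
- Styryl donor: 4-hydroxycinnamic acid is silylated as in step 5, through the bis-silyl compound F3, to (E)-3-[4-(triisopropylsilyloxy)phenyl]acrylic acid F4. Hunsdiecker-type bromodecarboxylation (N-bromosuccinimide, LiOAc cat., MeCN–H2O) gives the (E)-bromostyrene F5, and Mg in THF gives the Grignard reagent F6.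
- Conjugate addition: CuBr·SMe2-mediated 1,4-addition of F6 to F2 (THF, −40 °C) on the chelated imide, from the face away from the 4-phenyl group, should give the (3S)-adduct F7.
- Benzyl donor: p-cresol with iPr3SiCl and imidazole gives the silyl ether F8, and N-bromosuccinimide with azobisisobutyronitrile (PhCF3, 80 °C) gives 4-(triisopropylsilyloxy)benzyl bromide F9.
- Alkylation and release: the sodium enolate of F7 (NaN(SiMe3)2, THF, −78 °C) is alkylated by F9, again away from the 4-phenyl group, to the (2R,3R)-imide F10. LiBH4 (Et2O–MeOH, 0 °C) then removes the auxiliary reductively and gives 14.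

Step 4. Facial discrimination may be poor because the aryl and E-styryl arms of the ketone are similar in size and both conjugated, and some conjugate reduction may compete. The fallback replaces asymmetric catalysis by resolution with recycling. It sets out from chalcone 5 and returns at 6. Luche reduction (NaBH4, CeCl3·7H2O, MeOH, 0 °C) gives the racemic allylic alcohol F11. Preparative chromatography on an amylose tris(3,5-dimethylphenylcarbamate) phase (supercritical CO2–iPrOH with 0.1% Et3N) separates 6 from its (S)-enantiomer F12. F12 is oxidised back to 5 with MnO2 (CH2Cl2) and reduced again.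

Step 11. The open benzylic cation may lose a proton towards C2=C3, which would scramble C3 on reprotonation. It may also be captured by the pendant arenes, methanol may add across the styryl alkene while MOM cleavage lags, or equilibration at C2 may stay incomplete. The fallback reverses the order of the two bonds at C2: O1–C2 is closed first as an acetal and ring B is added last. It sets out from aldehyde 15, bypasses steps 10 and 11, and returns at 21. TsOH·H2O (cat.) in MeOH removes the MOM group and closes the cyclic methyl acetal (3R,4R)-2,7-dimethoxy-3-[4-(triisopropylsilyloxy)benzyl]-4-[(E)-4-(triisopropylsilyloxy)styryl]chroman F13 as an anomer mixture. BF3·OEt2 (CH2Cl2, −40 °C) then activates F13 towards Friedel–Crafts C-arylation at C2 by 1,3-dimethoxybenzene (5 equiv) through its 4-position, as in aryl C-glycoside synthesis. The aryl group should enter trans to the C3 benzyl group, and because this arylation is reversible under the Lewis acid the all-equatorial isomer 21 should prevail.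

Further compounds
F1 | step 7 | (E)-3-[4-methoxy-2-(methoxymethoxy)phenyl]acrylic acid | COCOc1cc(OC)ccc1/C=C/C(=O)O
F2 | step 7 | (R)-3-{(E)-3-[4-methoxy-2-(methoxymethoxy)phenyl]acryloyl}-4-phenyloxazolidin-2-one | COCOc1cc(OC)ccc1/C=C/C(=O)N1[C@H](c2ccccc2)COC1=O
F3 | step 7 | triisopropylsilyl (E)-3-[4-(triisopropylsilyloxy)phenyl]acrylate | CC(C)[Si](OC(=O)/C=C/c1ccc(O[Si](C(C)C)(C(C)C)C(C)C)cc1)(C(C)C)C(C)C
F4 | step 7 | (E)-3-[4-(triisopropylsilyloxy)phenyl]acrylic acid | OC(=O)/C=C/c1ccc(O[Si](C(C)C)(C(C)C)C(C)C)cc1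
F5 | step 7 | (E)-[4-(2-bromovinyl)phenoxy]triisopropylsilane | Br/C=C/c1ccc(O[Si](C(C)C)(C(C)C)C(C)C)cc1
F6 | step 7 | (E)-{2-[4-(triisopropylsilyloxy)phenyl]vinyl}magnesium bromide | Br[Mg]/C=C/c1ccc(O[Si](C(C)C)(C(C)C)C(C)C)cc1
F7 | step 7 | (R)-3-{(S,E)-3-[4-methoxy-2-(methoxymethoxy)phenyl]-5-[4-(triisopropylsilyloxy)phenyl]pent-4-enoyl}-4-phenyloxazolidin-2-one | O=C(C[C@H](c1ccc(OC)cc1OCOC)/C=C/c1ccc(O[Si](C(C)C)(C(C)C)C(C)C)cc1)N1[C@H](c2ccccc2)COC1=O
F8 | step 7 | triisopropyl(p-tolyloxy)silane | Cc1ccc(O[Si](C(C)C)(C(C)C)C(C)C)cc1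
F9 | step 7 | [4-(bromomethyl)phenoxy]triisopropylsilane | BrCc1ccc(O[Si](C(C)C)(C(C)C)C(C)C)cc1
F10 | step 7 | (R)-3-{(2R,3R,E)-3-[4-methoxy-2-(methoxymethoxy)phenyl]-2-[4-(triisopropylsilyloxy)benzyl]-5-[4-(triisopropylsilyloxy)phenyl]pent-4-enoyl}-4-phenyloxazolidin-2-one | O=C([C@H](Cc1ccc(O[Si](C(C)C)(C(C)C)C(C)C)cc1)[C@H](c1ccc(OC)cc1OCOC)/C=C/c1ccc(O[Si](C(C)C)(C(C)C)C(C)C)cc1)N1[C@H](c2ccccc2)COC1=O
F11 | step 4 | racemic (E)-3-[4-methoxy-2-(methoxymethoxy)phenyl]-1-[4-(triisopropylsilyloxy)phenyl]prop-2-en-1-ol | OC(/C=C/c1ccc(OC)cc1OCOC)c1ccc(O[Si](C(C)C)(C(C)C)C(C)C)cc1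
F12 | step 4 | (S,E)-3-[4-methoxy-2-(methoxymethoxy)phenyl]-1-[4-(triisopropylsilyloxy)phenyl]prop-2-en-1-ol | O[C@@H](/C=C/c1ccc(OC)cc1OCOC)c1ccc(O[Si](C(C)C)(C(C)C)C(C)C)cc1
F13 | step 11 | (3R,4R)-2,7-dimethoxy-3-[4-(triisopropylsilyloxy)benzyl]-4-[(E)-4-(triisopropylsilyloxy)styryl]chroman (anomer mixture) | COc1ccc2c(c1)OC(OC)[C@H](Cc1ccc(O[Si](C(C)C)(C(C)C)C(C)C)cc1)[C@H]2/C=C/c1ccc(O[Si](C(C)C)(C(C)C)C(C)C)cc1
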